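## Retrosynthetic overview

1. Target 29 ⇒ seco-diene 28: the ten-membered carbocycle is closed last, by ring-closing metathesis at the ring-cis C4=C5 alkene.
2. 28 ⇒ bromobutenolide 25 + acrolein 26: the key C6–C7 bond is made by an intermolecular zinc-mediated carbonyl allylation, which sets C6 and C7 and turns the butenolide into the α-methylene-γ-lactone.
3. 25 ⇒ acrylate ester 22 ⇒ vinyl carbinol 16: the butenolide is the first ring formed (ring-closing metathesis); C8 comes from (S)-epichlorohydrin 12.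
4. 16 ⇒ alkenyl iodide 11 + 12; the C1=C10 geometry comes from syn-hydrostannation of ynoate 7, itself made from hex-5-yn-1-ol 1 by α-methylenation and C-acylation.
5. Ring order: butenolide, then (in the key step) α-methylene lactone, then the ten-membered ring.

Assumption: germacrane numbering is used for the skeleton (ring C1–C10, lactone C11–C13 closed to O–C8, C14 on C10, C15 on C4). The stereochemical outcome of step 21 is predicted from a chair transition-state model, not taken from a measured result on this substrate.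

## Route

Step 1
Reactants: 1 hex-5-yn-1-ol
Product: 2 hex-5-ynal
Conditions: TEMPO (10 mol %), PhI(OAc)2, CH2Cl2, 0 °C to rt
Reagents that add atoms: none
Why: TEMPO-catalysed oxoammonium oxidation stops at the aldehyde and leaves the terminal alkyne untouched.

Step 2
Reactants: 2 hex-5-ynal
Product: 3 2-methylidenehex-5-ynal
Conditions: 37 % aq. CH2O, pyrrolidine (10 mol %), EtCO2H (10 mol %), i-PrOH, 45 °C
Reagents that add atoms: formaldehyde, C=O
Why: Amine-catalysed Mannich condensation (enamine plus iminium, then amine elimination) α-methylenates the unbranched aldehyde, giving C4 with its exocyclic CH2 and C15 as the aldehyde.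

Step 3
Reactants: 3 2-methylidenehex-5-ynal
Product: 4 2-methylidenehex-5-yn-1-ol
Conditions: NaBH4, CeCl3·7H2O, MeOH, 0 °C
Reagents that add atoms: none
Why: Luche reduction gives clean 1,2-reduction of the enal to the allylic alcohol.

Step 4
Reactants: 4 2-methylidenehex-5-yn-1-ol
Product: 5 1-methoxy-4-{[(2-methylidenehex-5-yn-1-yl)oxy]methyl}benzene
Conditions: NaH, 4-MeOC6H4CH2Cl, Bu4NI (cat.), THF/DMF, 0 °C to rt
Reagents that add atoms: 4-methoxybenzyl chloride, COc1ccc(CCl)cc1
Why: Williamson etherification protects O15 as a PMB ether that survives the organolithium and hydride steps and is later removed oxidatively.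

Step 5
Reactants: 5 1-methoxy-4-{[(2-methylidenehex-5-yn-1-yl)oxy]methyl}benzene
Product: 7 methyl 7-[(4-methoxybenzyl)oxy]-6-methylidenehept-2-ynoate, via lithium acetylide 6 (not isolated)
Conditions: n-BuLi, THF, −78 °C; ClCO2Me, −78 to 0 °C
Reagents that add atoms: methyl chloroformate, COC(=O)Cl
Why: Deprotonation of the terminal alkyne and C-acylation of the acetylide gives the ynoate and brings in C14.

Step 6
Reactants: 7 methyl 7-[(4-methoxybenzyl)oxy]-6-methylidenehept-2-ynoate
Product: 8 methyl (2E)-7-[(4-methoxybenzyl)oxy]-6-methylidene-2-(tributylstannyl)hept-2-enoate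
Conditions: Bu3SnH, Pd(PPh3)4 (2 mol %), THF, 0 °C to rt
Reagents that add atoms: tributyltin hydride, CCCC[SnH](CCCC)CCCC
Why: Zerovalent-palladium-catalysed hydrostannation of a 2-ynoate adds H and Sn syn with tin α to the ester, which fixes the C1=C10 geometry (C14 cis to C2).

Step 7
Reactants: 8 methyl (2E)-7-[(4-methoxybenzyl)oxy]-6-methylidene-2-(tributylstannyl)hept-2-enoate
Product: 9 (2E)-7-[(4-methoxybenzyl)oxy]-6-methylidene-2-(tributylstannyl)hept-2-en-1-ol
Conditions: i-Bu2AlH (2.3 equiv), CH2Cl2, −78 °C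
Reagents that add atoms: none
Why: Hydride reduction of the ester to the allylic alcohol (C14 at its final oxidation level) removes the conjugated carbonyl so the olefin cannot isomerise later.

Step 8
Reactants: 9 (2E)-7-[(4-methoxybenzyl)oxy]-6-methylidene-2-(tributylstannyl)hept-2-en-1-ol
Product: 10 (2E)-2-iodo-7-[(4-methoxybenzyl)oxy]-6-methylidenehept-2-en-1-ol
Conditions: I2, CH2Cl2, 0 °C, dark
Reagents that add atoms: iodine, II
Why: Iododestannylation is an ipso electrophilic substitution with retention of olefin geometry and is much faster than any reaction of the isolated alkenes.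

Step 9
Reactants: 10 (2E)-2-iodo-7-[(4-methoxybenzyl)oxy]-6-methylidenehept-2-en-1-ol
Product: 11 (2E)-2-iodo-1,7-bis[(4-methoxybenzyl)oxy]-6-methylidenehept-2-ene
Conditions: NaH, 4-MeOC6H4CH2Cl, Bu4NI (cat.), THF/DMF, 0 °C to rt
Reagents that add atoms: 4-methoxybenzyl chloride, COc1ccc(CCl)cc1
Why: A second Williamson etherification protects O14 like O15, so both can be exchanged for acetate in one operation.

Step 10
Reactants: 11 (2E)-2-iodo-1,7-bis[(4-methoxybenzyl)oxy]-6-methylidenehept-2-ene, 12 (S)-epichlorohydrin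
Product: 14 (2S,4Z)-1-chloro-4,8-bis{[(4-methoxybenzyl)oxy]methyl}nona-4,8-dien-2-ol, via alkenyllithium 13 (not isolated)
Conditions: t-BuLi (2.1 equiv), Et2O, −78 °C; then 12, BF3·OEt2, −78 °C
Reagents that add atoms: none
Why: Iodine–lithium exchange with retention gives the alkenyllithium, which opens the BF3-activated epoxide at its unsubstituted carbon (SN2), so C9–C10 is formed with the olefin geometry intact and C8 is taken unchanged from the chiral pool.

Step 11
Reactants: 14 (2S,4Z)-1-chloro-4,8-bis{[(4-methoxybenzyl)oxy]methyl}nona-4,8-dien-2-ol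
Product: 15 (2S)-2-[(2Z)-2,6-bis{[(4-methoxybenzyl)oxy]methyl}hepta-2,6-dien-1-yl]oxirane
Conditions: K2CO3, MeOH, rt
Reagents that add atoms: none
Why: Intramolecular Williamson displacement of chloride by the alkoxide closes the epoxide without touching the C8–O bond, so C8 keeps its configuration.

Step 12
Reactants: 15 (2S)-2-[(2Z)-2,6-bis{[(4-methoxybenzyl)oxy]methyl}hepta-2,6-dien-1-yl]oxirane
Product: 16 (3S,5Z)-5,9-bis{[(4-methoxybenzyl)oxy]methyl}deca-1,5,9-trien-3-ol
Conditions: Me3SI, n-BuLi, THF, −10 °C to rt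
Reagents that add atoms: trimethylsulfonium iodide, C[S+](C)C.[I-]
Why: One-carbon epoxide homologation with dimethylsulfonium methylide (attack at the terminal carbon, then elimination of Me2S from the betaine) gives the vinyl carbinol with C8 untouched.

Step 13
Reactants: 17 ethyl 2-(hydroxymethyl)prop-2-enoate
Product: 18 ethyl 2-({[tert-butyl(dimethyl)silyl]oxy}methyl)prop-2-enoate
Conditions: TBSCl, imidazole, CH2Cl2, 0 °C to rt
Reagents that add atoms: tert-butyldimethylsilyl chloride, CC(C)(C)[Si](C)(C)Cl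
Why: Silylation masks the future C13 oxygen with a group orthogonal to the PMB ethers and to the later acetates.

Step 14
Reactants: 18 ethyl 2-({[tert-butyl(dimethyl)silyl]oxy}methyl)prop-2-enoate
Product: 19 2-({[tert-butyl(dimethyl)silyl]oxy}methyl)prop-2-enoic acid
Conditions: LiOH·H2O, THF/H2O, 0 °C; then 1 M HCl to pH 3
Reagents that add atoms: lithium hydroxide, [Li+].[OH-]
Why: Saponification of the ethyl ester at 0 °C leaves the primary silyl ether intact and gives the acid that carries C11, C12 and C13.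

Step 15
Reactants: 16 (3S,5Z)-5,9-bis{[(4-methoxybenzyl)oxy]methyl}deca-1,5,9-trien-3-ol, 19 2-({[tert-butyl(dimethyl)silyl]oxy}methyl)prop-2-enoic acid
Product: 20 (3S,5Z)-5,9-bis{[(4-methoxybenzyl)oxy]methyl}deca-1,5,9-trien-3-yl 2-({[tert-butyl(dimethyl)silyl]oxy}methyl)prop-2-enoate
Conditions: DCC, DMAP (cat.), CH2Cl2, 0 °C to rt
Reagents that add atoms: none
Why: Steglich esterification acylates O8 without breaking the C8–O bond, so the stereocentre is retained.

Step 16
Reactants: 20 (3S,5Z)-5,9-bis{[(4-methoxybenzyl)oxy]methyl}deca-1,5,9-trien-3-yl 2-({[tert-butyl(dimethyl)silyl]oxy}methyl)prop-2-enoate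
Product: 21 (3S,5Z)-5,9-bis(hydroxymethyl)deca-1,5,9-trien-3-yl 2-({[tert-butyl(dimethyl)silyl]oxy}methyl)prop-2-enoate
Conditions: DDQ (2.4 equiv), CH2Cl2/pH 7 buffer, 0 °C
Reagents that add atoms: none
Why: Oxidative PMB cleavage with DDQ frees both primary allylic alcohols under neutral conditions that spare the ester, the silyl ether and all alkenes.

Step 17
Reactants: 21 (3S,5Z)-5,9-bis(hydroxymethyl)deca-1,5,9-trien-3-yl 2-({[tert-butyl(dimethyl)silyl]oxy}methyl)prop-2-enoate
Product: 22 (3S,5Z)-5,9-bis(acetoxymethyl)deca-1,5,9-trien-3-yl 2-({[tert-butyl(dimethyl)silyl]oxy}methyl)prop-2-enoate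
Conditions: Ac2O, pyridine, DMAP (cat.), CH2Cl2, 0 °C
Reagents that add atoms: acetic anhydride, CC(=O)OC(C)=O
Why: Acetylation installs the two acetates of the target before the base-sensitive butenolide exists, and no later step uses strong base or hydride.

Step 18
Reactants: 22 (3S,5Z)-5,9-bis(acetoxymethyl)deca-1,5,9-trien-3-yl 2-({[tert-butyl(dimethyl)silyl]oxy}methyl)prop-2-enoate
Product: 23 (5S)-5-[(2Z)-2,6-bis(acetoxymethyl)hepta-2,6-dien-1-yl]-3-({[tert-butyl(dimethyl)silyl]oxy}methyl)furan-2(5H)-one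
Conditions: second-generation Grubbs catalyst RuCl2(=CHPh)(H2IMes)(PCy3) (5 mol %), toluene (5 mM), 80 °C
Reagents that add atoms: none
Why: Ring-closing metathesis between the vinyl group and the 2-substituted acrylate forms the five-membered butenolide far faster than any larger ring (the only alternative would hold a trans alkene in an eight-membered ring), and C8 is not involved.

Step 19
Reactants: 23 (5S)-5-[(2Z)-2,6-bis(acetoxymethyl)hepta-2,6-dien-1-yl]-3-({[tert-butyl(dimethyl)silyl]oxy}methyl)furan-2(5H)-one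
Product: 24 (5S)-5-[(2Z)-2,6-bis(acetoxymethyl)hepta-2,6-dien-1-yl]-3-(hydroxymethyl)furan-2(5H)-one
Conditions: HF·pyridine, pyridine, THF, 0 °C to rt
Reagents that add atoms: none
Why: Buffered fluoride desilylation frees the C13 alcohol without acetate migration or epimerisation of the butenolide γ-carbon.

Step 20
Reactants: 24 (5S)-5-[(2Z)-2,6-bis(acetoxymethyl)hepta-2,6-dien-1-yl]-3-(hydroxymethyl)furan-2(5H)-one
Product: 25 (5S)-5-[(2Z)-2,6-bis(acetoxymethyl)hepta-2,6-dien-1-yl]-3-(bromomethyl)furan-2(5H)-one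
Conditions: CBr4, PPh3, CH2Cl2, 0 °C
Reagents that add atoms: carbon tetrabromide, BrC(Br)(Br)Br
Why: The Appel reaction converts the primary allylic alcohol into the allylic bromide under neutral conditions, giving the cyclic 2-(bromomethyl)acrylate needed for the allylation.

Step 21
Reactants: 25 (5S)-5-[(2Z)-2,6-bis(acetoxymethyl)hepta-2,6-dien-1-yl]-3-(bromomethyl)furan-2(5H)-one, 26 acrolein
Product: 28 (4S,5S)-5-[(2Z)-2,6-bis(acetoxymethyl)hepta-2,6-dien-1-yl]-4-[(1R)-1-hydroxyprop-2-en-1-yl]-3-methylideneoxolan-2-one, via allylzinc bromide 27 (not isolated)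
Conditions: Zn dust, THF/sat. aq. NH4Cl (2:1), 0 °C to rt
Reagents that add atoms: none
Why: In this Barbier-type carbonyl allylation the allylzinc adds through C7 (SE2') to the aldehyde carbon in a chair Zimmerman–Traxler transition state on the butenolide face anti to the C8 side chain, which sets C7 (S, trans to C9) and C6 (R, from the ring-fixed E-type allyl geometry with the vinyl group equatorial) and creates the α-methylene lactone.

Step 22
Reactants: 28 (4S,5S)-5-[(2Z)-2,6-bis(acetoxymethyl)hepta-2,6-dien-1-yl]-4-[(1R)-1-hydroxyprop-2-en-1-yl]-3-methylideneoxolan-2-one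
Product: 29 (6R,7S,8S)-14,15-diacetoxy-6-hydroxygermacra-1(10)Z,4E,11(13)-trien-12,8-olide (CNP0594234.1)
Conditions: second-generation Hoveyda–Grubbs catalyst RuCl2(=CH-C6H4-2-O-i-Pr)(H2IMes) (15 mol %, in portions), 1,4-benzoquinone (20 mol %), toluene (1 mM), 80 °C, Ar sparge
Reagents that add atoms: none
Why: Ring-closing metathesis between the C5 vinyl group and the 1,1-disubstituted C4 alkene expels ethene and closes the ten-membered ring as the ring-cis trisubstituted alkene (C3 cis to C6, 4E), the favoured geometry for a ring of this size, without touching any stereocentre.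

## Compound list

1 | hex-5-yn-1-ol | OCCCCC#C | starting material
2 | hex-5-ynal | O=CCCCC#C | intermediate
3 | 2-methylidenehex-5-ynal | O=CC(=C)CCC#C | intermediate
4 | 2-methylidenehex-5-yn-1-ol | OCC(=C)CCC#C | intermediate
5 | 1-methoxy-4-{[(2-methylidenehex-5-yn-1-yl)oxy]methyl}benzene | COc1ccc(COCC(=C)CCC#C)cc1 | intermediate
6 | lithium acetylide of 5 | COc1ccc(COCC(=C)CCC#C[Li])cc1 | intermediate (not isolated)
7 | methyl 7-[(4-methoxybenzyl)oxy]-6-methylidenehept-2-ynoate | COC(=O)C#CCCC(=C)COCc1ccc(OC)cc1 | intermediate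
8 | methyl (2E)-7-[(4-methoxybenzyl)oxy]-6-methylidene-2-(tributylstannyl)hept-2-enoate (ester cis to the chain) | COC(=O)/C(=C\CCC(=C)COCc1ccc(OC)cc1)[Sn](CCCC)(CCCC)CCCC | intermediate
9 | (2E)-7-[(4-methoxybenzyl)oxy]-6-methylidene-2-(tributylstannyl)hept-2-en-1-ol | OC/C(=C\CCC(=C)COCc1ccc(OC)cc1)[Sn](CCCC)(CCCC)CCCC | intermediate
10 | (2E)-2-iodo-7-[(4-methoxybenzyl)oxy]-6-methylidenehept-2-en-1-ol | OC/C(I)=C\CCC(=C)COCc1ccc(OC)cc1 | intermediate
11 | (2E)-2-iodo-1,7-bis[(4-methoxybenzyl)oxy]-6-methylidenehept-2-ene | COc1ccc(COC/C(I)=C\CCC(=C)COCc2ccc(OC)cc2)cc1 | intermediate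
12 | (S)-epichlorohydrin | ClC[C@@H]1CO1 | starting material
13 | (2Z)-1,7-bis[(4-methoxybenzyl)oxy]-6-methylidenehept-2-en-2-yllithium | COc1ccc(COC/C([Li])=C\CCC(=C)COCc2ccc(OC)cc2)cc1 | intermediate (not isolated)
14 | (2S,4Z)-1-chloro-4,8-bis{[(4-methoxybenzyl)oxy]methyl}nona-4,8-dien-2-ol | ClC[C@@H](O)C/C(COCc1ccc(OC)cc1)=C/CCC(=C)COCc1ccc(OC)cc1 | intermediate
15 | (2S)-2-[(2Z)-2,6-bis{[(4-methoxybenzyl)oxy]methyl}hepta-2,6-dien-1-yl]oxirane | C1O[C@H]1C/C(COCc2ccc(OC)cc2)=C/CCC(=C)COCc2ccc(OC)cc2 | intermediate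
16 | (3S,5Z)-5,9-bis{[(4-methoxybenzyl)oxy]methyl}deca-1,5,9-trien-3-ol | C=C[C@@H](O)C/C(COCc1ccc(OC)cc1)=C/CCC(=C)COCc1ccc(OC)cc1 | intermediate
17 | ethyl 2-(hydroxymethyl)prop-2-enoate | CCOC(=O)C(=C)CO | starting material
18 | ethyl 2-({[tert-butyl(dimethyl)silyl]oxy}methyl)prop-2-enoate | CCOC(=O)C(=C)CO[Si](C)(C)C(C)(C)C | intermediate
19 | 2-({[tert-butyl(dimethyl)silyl]oxy}methyl)prop-2-enoic acid | OC(=O)C(=C)CO[Si](C)(C)C(C)(C)C | intermediate
20 | (3S,5Z)-5,9-bis{[(4-methoxybenzyl)oxy]methyl}deca-1,5,9-trien-3-yl 2-({[tert-butyl(dimethyl)silyl]oxy}methyl)prop-2-enoate | C=C[C@@H](OC(=O)C(=C)CO[Si](C)(C)C(C)(C)C)C/C(COCc1ccc(OC)cc1)=C/CCC(=C)COCc1ccc(OC)cc1 | intermediate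
21 | (3S,5Z)-5,9-bis(hydroxymethyl)deca-1,5,9-trien-3-yl 2-({[tert-butyl(dimethyl)silyl]oxy}methyl)prop-2-enoate | C=C[C@@H](OC(=O)C(=C)CO[Si](C)(C)C(C)(C)C)C/C(CO)=C/CCC(=C)CO | intermediate
22 | (3S,5Z)-5,9-bis(acetoxymethyl)deca-1,5,9-trien-3-yl 2-({[tert-butyl(dimethyl)silyl]oxy}methyl)prop-2-enoate | C=C[C@@H](OC(=O)C(=C)CO[Si](C)(C)C(C)(C)C)C/C(COC(C)=O)=C/CCC(=C)COC(C)=O | intermediate
23 | (5S)-5-[(2Z)-2,6-bis(acetoxymethyl)hepta-2,6-dien-1-yl]-3-({[tert-butyl(dimethyl)silyl]oxy}methyl)furan-2(5H)-one | O=C1O[C@@H](C/C(COC(C)=O)=C/CCC(=C)COC(C)=O)C=C1CO[Si](C)(C)C(C)(C)C | intermediate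
24 | (5S)-5-[(2Z)-2,6-bis(acetoxymethyl)hepta-2,6-dien-1-yl]-3-(hydroxymethyl)furan-2(5H)-one | O=C1O[C@@H](C/C(COC(C)=O)=C/CCC(=C)COC(C)=O)C=C1CO | intermediate
25 | (5S)-5-[(2Z)-2,6-bis(acetoxymethyl)hepta-2,6-dien-1-yl]-3-(bromomethyl)furan-2(5H)-one | O=C1O[C@@H](C/C(COC(C)=O)=C/CCC(=C)COC(C)=O)C=C1CBr | intermediate
26 | acrolein (prop-2-enal) | C=CC=O | starting material
27 | allylzinc bromide of 25 (bromozinc on the exocyclic CH2) | O=C1O[C@@H](C/C(COC(C)=O)=C/CCC(=C)COC(C)=O)C=C1C[Zn]Br | intermediate (not isolated)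
28 | (4S,5S)-5-[(2Z)-2,6-bis(acetoxymethyl)hepta-2,6-dien-1-yl]-4-[(1R)-1-hydroxyprop-2-en-1-yl]-3-methylideneoxolan-2-one | C=C1C(=O)O[C@@H](C/C(COC(C)=O)=C/CCC(=C)COC(C)=O)[C@@H]1[C@H](O)C=C | intermediate
29 | (6R,7S,8S)-14,15-diacetoxy-6-hydroxygermacra-1(10)Z,4E,11(13)-trien-12,8-olide: ten-membered ring, trans-fused α-methylene-γ-lactone at C7/C8, free 6-OH | C=C1C(=O)O[C@H]2C/C(COC(C)=O)=C/CC/C(COC(C)=O)=C\[C@@H](O)[C@H]12 | target

## Step count and risks

Total steps: 22. Longest linear sequence: 20 (steps 1–12 and 15–22, from 1); steps 13–14 prepare acid 19.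

Three steps most likely to fail:

1. Step 22, closing the ten-membered ring. The ring is strained, a trisubstituted alkene must form, and the free vinyl carbinol can dimerise or be isomerised to a ketone by ruthenium hydrides. Fallback, changing the substrate rather than the catalyst: set out from bromide 25 and run the zinc allylation (through 27) with (E)-but-2-enal in place of 26 to give the propenyl carbinol F5. Cap O6 with Et3SiCl/imidazole to give the silyl ether F6. Metathesis of this internal-olefin substrate loses propene, forms no ruthenium methylidene and cannot isomerise the carbinol; it gives the silylated macrocycle F7. HF·pyridine then removes the silyl group and the route comes back at 29.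

2. Step 21, the key allylation. Risks are an open or boat transition state giving the C6 epimer, attack through the exocyclic carbon, and acrolein polymerisation in the aqueous medium. Fallback, allylboration instead of Barbier allylation: set out from bromide 25 and borylate it with B2pin2 and Pd2(dba)3 in toluene at rt, where the unactivated allylic acetates do not ionise, to give the pinacol allylboronate F4. F4 adds to acrolein 26 in toluene (rt to 50 °C, or Sc(OTf)3 10 mol % at −78 °C) through an obligatory closed six-membered transition state with the same anti, trans sense. Hydrolytic work-up comes back at 28.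

3. Step 10, the alkenyllithium opening of epichlorohydrin. The alkenyllithium carries an allylic ether and can eliminate to an allene on warming, and the BF3-mediated opening is only moderately efficient. Fallback, forming C9–C10 from an sp carbon and setting the olefin afterwards: set out from alkyne 5 and open 12 with its lithium acetylide 6 and BF3·OEt2 at −78 °C to give the chloro-alkynol F1. Hydroxyl-directed trans-hydrostannation (Bu3SnH, [Cp*RuCl]4 cat., CH2Cl2) puts tin on the alkyne carbon nearer the carbinol and hydrogen anti to it, giving the (Z)-alkenylstannane F2. Iodine converts F2 with retention into the (Z)-alkenyl iodide F3. Stille coupling of F3 with tributyl{[(4-methoxybenzyl)oxy]methyl}stannane (Pd(PPh3)4, CuI, DMF, 60 °C) installs C14 with retention and comes back at 14.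

## Further compounds

F1 | step 10 | (2S)-1-chloro-8-{[(4-methoxybenzyl)oxy]methyl}non-8-en-4-yn-2-ol | ClC[C@@H](O)CC#CCCC(=C)COCc1ccc(OC)cc1
F2 | step 10 | (2S,4Z)-1-chloro-8-{[(4-methoxybenzyl)oxy]methyl}-4-(tributylstannyl)nona-4,8-dien-2-ol | ClC[C@@H](O)C/C(=C/CCC(=C)COCc1ccc(OC)cc1)[Sn](CCCC)(CCCC)CCCC
F3 | step 10 | (2S,4Z)-1-chloro-4-iodo-8-{[(4-methoxybenzyl)oxy]methyl}nona-4,8-dien-2-ol | ClC[C@@H](O)C/C(I)=C/CCC(=C)COCc1ccc(OC)cc1
F4 | step 21 | (5S)-5-[(2Z)-2,6-bis(acetoxymethyl)hepta-2,6-dien-1-yl]-3-[(4,4,5,5-tetramethyl-1,3,2-dioxaborolan-2-yl)methyl]furan-2(5H)-one | O=C1O[C@@H](C/C(COC(C)=O)=C/CCC(=C)COC(C)=O)C=C1CB1OC(C)(C)C(C)(C)O1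
F5 | step 22 | (4S,5S)-5-[(2Z)-2,6-bis(acetoxymethyl)hepta-2,6-dien-1-yl]-4-[(1R,2E)-1-hydroxybut-2-en-1-yl]-3-methylideneoxolan-2-one | C=C1C(=O)O[C@@H](C/C(COC(C)=O)=C/CCC(=C)COC(C)=O)[C@@H]1[C@H](O)/C=C/C
F6 | step 22 | O-triethylsilyl ether of F5 (same configuration) | C=C1C(=O)O[C@@H](C/C(COC(C)=O)=C/CCC(=C)COC(C)=O)[C@@H]1[C@H](O[Si](CC)(CC)CC)/C=C/C
F7 | step 22 | 6-O-triethylsilyl ether of 29 (same configuration) | C=C1C(=O)O[C@H]2C/C(COC(C)=O)=C/CC/C(COC(C)=O)=C\[C@@H](O[Si](CC)(CC)CC)[C@H]12
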